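Compound numbers used below are those of the compound list that follows the steps. Furanone numbering (O1, C2 carbonyl, C3, C4, C5) is used for the ring atoms throughout, also in the open-chain precursors.

## Analysis of the target

The target 21 is (R)-4-(4-hydroxyphenyl)-5-{[4-hydroxy-3-(3-methylbut-2-en-1-yl)phenyl]methyl}-3-methoxyfuran-2(5H)-one: one five-membered unsaturated lactone and two benzene rings, nothing else cyclic. C3 carries a methoxy group, so the C3=C4 bond is both an enol ether and the α,β-bond of the lactone. C4 carries the 4-hydroxyphenyl ring and C5 the 4-hydroxy-3-prenylbenzyl group. C5 is the only stereocentre, (R), and it has no neighbouring stereocentre from which its configuration could be relayed. Its hydrogen is γ to the carbonyl through C3=C4, so a strong base can remove it to give a flat 2-oxidofuran and thereby racemise the compound. The ortho-prenylphenol closes to a 2,2-dimethylchroman under strong acid, and the two free phenols are open to oxidation and alkylation. The synthesis is hard because C5 must be set in the absolute sense next to a fully substituted alkene whose three different substituents have to be placed without regiochemical ambiguity, and because only one of the two phenol rings carries the prenyl group. The strategy rests on reading C3=C4–C5 as what is left of an allene C3=C4=C5 whose C3 already bears the methoxy group and the carboxyl carbon C2. Adding the aryl group to the central carbon C4 and the carboxyl oxygen O1 to the terminal carbon C5 makes the ring, and the allene axis becomes the C5 centre.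

## Retrosynthetic reasoning

**21 from 20.** Only the two acetal O–CH2 bonds on the phenol oxygens are cut. Methoxymethyl ethers are chosen because they pass through two saponifications, an acid chloride, a ketene and a palladium step unchanged. They leave by acid-catalysed acetal exchange, which is much faster than protonation of the prenyl alkene. The forward step must free both phenols without closing the chroman.

**20 from 17 and 19.** The bonds C4–aryl and O1–C5 are cut together. This is the place to cut because one catalytic event then forms the ring, puts the aryl group on C4 and creates C5. The regiochemistry cannot go astray: an arylpalladium species delivers carbon only to the central allene carbon, and the carboxyl group already sits on C3. The gain is that the single stereocentre is not induced by a reagent but transferred from the axis of 17. The forward reaction has to place the aryl group on C4 from the methoxy side of the C4=C5 bond, bring O1 to C5 from the carboxyl side, and do both before the axial information is lost.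

**17 from 16, and 16 from 14 and 15.** No skeletal bond is cut; the axis is obtained by resolution. An allenoic acid offers a carboxylate for salt formation with the chiral base 15, and a crystalline salt can be brought to full enantiopurity before the key step. The acid is set free from 16 before the coupling, because the vinyl group of the alkaloid could itself be arylated by the palladium catalyst.

**14 from 13, and 13 from 6 and 9.** The C3=C4 bond is cut. In the forward sense it is made by a Wittig olefination of ketene 12 (C4 is the ketene carbonyl carbon, C5 its CH) with phosphorane 11, which brings C3 with its methoxy group and the ester carbon C2. Ketene 12 comes from acid 6 through acid chloride 10, and 11 from salt 9. A phosphorane is preferred to a phosphonate carbanion: the carbanion would be protonated by the ammonium salt that ketene generation releases and acylated by the acid chloride, whereas a stabilised phosphorane coexists with that medium. Saponification of 13 then gives 14. Salt 9 is made from 7 and 8 by quaternisation.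

**6 from 5, and 5 from 3 and 4.** The aryl–prenyl bond is cut. A Stille coupling between bromide 3 and stannane 4 places the prenyl group exactly where the bromine was, which avoids the O- versus C-alkylation and over-alkylation problems of a direct phenol prenylation. Saponification of 5 gives 6.

**3 from 2, and 2 from 1.** The C–Br bond and the acetal O–C bond are cut. In 1 the para position is occupied by the side chain, so bromination can only go ortho to the hydroxyl group. Protection of 2 gives 3.

**19 from 18.** The acetal O–C bond is cut; the second phenol is masked in the same way as the first, so that one final operation frees both.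

## Alternatives that were turned down

**Alternative 1:** The C3–C4 bond of a saturated lactone is cut and traced back to a carbene. An achiral diazoacetate A2 of a symmetric 1,3-diarylpropan-2-ol would lose nitrogen on a chiral dirhodium tetracarboxamidate catalyst (divalent rhodium). The carbene carbon C3 would insert into one of the two enantiotopic benzylic C–H arms and give the cis-lactone A1, with C5 and C4 both set.
- For it: the chirality comes from a catalyst acting on an achiral substrate, and insertion into an electron-rich benzylic C–H to form a five-membered ring is the favoured mode of such carbenes. On the origin of chirality it is stronger than the chosen route, which discards half of a racemate.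
- Against it: A1 has the wrong oxidation level at C3 and C4 and no oxygen at C3. Hydroxylation, oxidation to the α-keto lactone and O-methylation would have to follow, all through enolates next to the labile C5–H, and the C4 centre is made only to be destroyed.
- The more serious flaw is structural. The desymmetrisation needs two identical aryl arms, but the target's rings differ by the prenyl group. After the key step the two silyloxyphenyl rings of A1 cannot be told apart chemically, and prenylation before it destroys the symmetry on which the step depends.
- In exchange for the resolution, the chosen route delivers C3 oxygen, the C3=C4 bond and both different aryl rings in place at the end of its key step, with one deprotection left.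

**Alternative 2:** The O1–C2 bond and the C5–H bond are cut. The racemic hydroxycyclobutenone A4, assembled from dimethyl squarate A5 by two carbonyl additions, would open under light to a hydroxyvinylketene. Its hydroxyl would add to the ketene carbon to give a 2-hydroxyfuran, and a chiral bifunctional proton shuttle would then protonate C5 to give A3.
- For it: A5 supplies C2, C3, C4, C5 and the methoxy oxygen at once, both aryl units enter as organometallics, and the order of additions fixes the substitution pattern. In step count and convergence this plan is clearly stronger than the chosen one.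
- Against it: the stereocentre arises by delivery of a proton to C5 of a flat, achiral intermediate, far from the only polar handle at C2. The same shuttle is a base that can take the vinylogously acidic proton of A3 off again, so any selectivity could be lost by equilibration. Protonation at C3 instead of C5 and reactions of the ketene with the prenyl alkene are further exits.
- The chosen route is longer, but its C5 configuration is fixed by a stereospecific bond formation from a precursor whose enantiopurity can be measured and raised by recrystallisation beforehand.

**Alternative 3:** The bonds C4–C3, C3–C2 and C2–O1 are cut, C2 and C3 coming from two molecules of carbon monoxide A8. The enantiopure trans-epoxide A7 would be opened at the benzylic carbon C4 by a cobalt carbonyl catalyst under phase-transfer conditions with aqueous alkali and a methylating promoter. It would take up two A8 and close to the enolised 3-hydroxyfuranone A6, which O-methylation would convert into the protected target.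
- For it: C5 is carried over untouched from an epoxide that catalytic asymmetric epoxidation could supply, and three bonds form in one step. On bonds per step and on origin of chirality it is stronger than the chosen route.
- Against it: this double carbonylation belongs to monosubstituted aryl oxiranes. A7 is 1,2-disubstituted, so attack at C4 is hindered, and its 4-alkoxyphenyl group favours ionisation and rearrangement to a ketone over carbonylation. Hot aqueous alkali and cobalt hydride species are also poor company for the prenyl alkene (isomerisation, hydroformylation). The electron-rich styrene-type epoxide is itself acid-labile and awkward to make and handle.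
- The chosen key step runs in a weakly basic organic medium on a substrate class (4-monosubstituted 2,3-allenoic acids) for which the coupling–cyclisation is established, so its uncertainty is confined to the effect of the 2-methoxy group.

Key step: step 11

Assumption 1: base 15 can be chosen so that, of the two diastereomeric salts of acid 14, the one containing the (Sa) acid is the less soluble; failing that, the (Sa) acid is taken from the mother liquor and the route is otherwise unchanged.

Assumption 2: the α-chloro ether 7 is taken to be a catalogue compound.

## Steps

Step 1
Reactants: 1 methyl 3-(4-hydroxyphenyl)propanoate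
Product: 2 methyl 3-(3-bromo-4-hydroxyphenyl)propanoate
Conditions: NBS (1.0 equiv), MeCN, 0 °C to rt
Reagents that add atoms: N-bromosuccinimide, O=C1CCC(=O)N1Br
Why: Electrophilic aromatic bromination; the para position is blocked by the side chain, so the hydroxyl group directs to its ortho position, and one equivalent at low temperature should hold the reaction at mono-bromination.

Step 2
Reactants: 2 methyl 3-(3-bromo-4-hydroxyphenyl)propanoate
Product: 3 methyl 3-[3-bromo-4-(methoxymethoxy)phenyl]propanoate
Conditions: MOMCl, iPr2NEt, CH2Cl2, 0 °C to rt
Reagents that add atoms: chloromethyl methyl ether, COCCl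
Why: O-Alkylation of the phenol by the α-chloro ether (acetal formation); the resulting ether is stable to hydroxide, amines and palladium catalysis, which the later steps require.

Step 3
Reactants: 3 methyl 3-[3-bromo-4-(methoxymethoxy)phenyl]propanoate; 4 tributyl(3-methylbut-2-en-1-yl)stannane
Product: 5 methyl 3-[4-(methoxymethoxy)-3-(3-methylbut-2-en-1-yl)phenyl]propanoate
Conditions: Pd(PPh3)4 (5 mol %), DMF, 100 °C
Reagents that add atoms: none
Why: Stille coupling: oxidative addition of the aryl bromide to zerovalent palladium, transfer of the allyl group from tin and reductive elimination at the less substituted allyl terminus should give the linear prenyl arene; ester and acetal are inert.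

Step 4
Reactants: 5 methyl 3-[4-(methoxymethoxy)-3-(3-methylbut-2-en-1-yl)phenyl]propanoate
Product: 6 3-[4-(methoxymethoxy)-3-(3-methylbut-2-en-1-yl)phenyl]propanoic acid
Conditions: LiOH·H2O, THF/MeOH/H2O, rt; then 1 M HCl to pH 4, 0 °C
Reagents that add atoms: lithium hydroxide, [Li+].[OH-]
Why: Saponification of the methyl ester by acyl substitution with hydroxide; acidification only to pH 4 in the cold leaves the aryl acetal and the prenyl alkene untouched.

Step 5
Reactants: 7 methyl 2-chloro-2-methoxyacetate; 8 triphenylphosphane
Product: 9 (1,2-dimethoxy-2-oxoethyl)triphenylphosphonium chloride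
Conditions: toluene, rt; salt filtered off
Reagents that add atoms: none
Why: Quaternisation of the phosphane by an α-chloro ether that ionises easily to an oxocarbenium ion; the salt is the methoxy member of the known family of alkoxy(alkoxycarbonyl)methyl phosphonium Wittig reagents and should precipitate from toluene.

Step 6
Reactants: 6 3-[4-(methoxymethoxy)-3-(3-methylbut-2-en-1-yl)phenyl]propanoic acid; 9 (1,2-dimethoxy-2-oxoethyl)triphenylphosphonium chloride
Product: 13 methyl 2-methoxy-5-[4-(methoxymethoxy)-3-(3-methylbut-2-en-1-yl)phenyl]penta-2,3-dienoate (racemic), via acid chloride 10 (not isolated), via phosphorane 11 (not isolated), via ketene 12 (not isolated)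
Conditions: 6, 1-chloro-N,N,2-trimethylprop-1-en-1-amine (1.05 equiv), CH2Cl2, 0 °C to rt; then this solution added slowly to 9 (1.2 equiv) and Et3N (2.5 equiv) in CH2Cl2, 0 °C to rt
Reagents that add atoms: none
Why: Wittig olefination of a ketene (allenoate synthesis from an acid chloride, a tertiary amine and a stabilised ylide): the chloroenamine forms 10 without free HCl, so acetal and prenyl survive, and Et3N frees ylide 11 from 9 and dehydrochlorinates 10 to ketene 12, whose carbonyl the ylide olefinates. Direct C-acylation of 11 by 10 followed by enolisation leads to the same betaine, so both paths should end in 13 and Ph3PO.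

Step 7
Reactants: 13 methyl 2-methoxy-5-[4-(methoxymethoxy)-3-(3-methylbut-2-en-1-yl)phenyl]penta-2,3-dienoate (racemic)
Product: 14 2-methoxy-5-[4-(methoxymethoxy)-3-(3-methylbut-2-en-1-yl)phenyl]penta-2,3-dienoic acid (racemic)
Conditions: LiOH·H2O (1.5 equiv), THF/H2O, 0 °C to rt; then cold 1 M HCl to pH 4, extraction at once
Reagents that add atoms: lithium hydroxide, [Li+].[OH-]
Why: Saponification of the methyl ester; 2-substituted 2,3-allenoates are hydrolysed by cold aqueous hydroxide without migration of the cumulated double bonds, and the mild acidification spares the allenyl ether and the acetal.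

Step 8
Reactants: 14 2-methoxy-5-[4-(methoxymethoxy)-3-(3-methylbut-2-en-1-yl)phenyl]penta-2,3-dienoic acid (racemic); 15 cinchonidine or cinchonine
Product: 16 cinchonidinium or cinchoninium (Sa)-2-methoxy-5-[4-(methoxymethoxy)-3-(3-methylbut-2-en-1-yl)phenyl]penta-2,3-dienoate (1:1 salt)
Conditions: 15 (1.0 equiv; alkaloid chosen for the required acid enantiomer), acetone, reflux to rt; recrystallised from acetone to constant optical rotation
Reagents that add atoms: none
Why: Classical resolution by diastereomeric salt formation with a cinchona base, a standard route to optically active 2,3-allenoic acids; the allene axis is fixed here by selection of one enantiomer, not by induction, and the crystalline salt allows the enantiopurity to be raised before the key step.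

Step 9
Reactants: 16 cinchonidinium or cinchoninium (Sa)-2-methoxy-5-[4-(methoxymethoxy)-3-(3-methylbut-2-en-1-yl)phenyl]penta-2,3-dienoate
Product: 17 (Sa)-2-methoxy-5-[4-(methoxymethoxy)-3-(3-methylbut-2-en-1-yl)phenyl]penta-2,3-dienoic acid; also (P); seen along the axis from the carboxyl-bearing carbon with CO2H up and OMe down, the CH2-aryl group on the far carbon points left
Conditions: EtOAc / 0.5 M aq HCl (1.1 equiv), 0 °C, short contact; dried and used directly
Reagents that add atoms: none
Why: Acid–base partition: cold dilute acid takes the alkaloid into water as its hydrochloride and the free acid goes into the organic phase; contact is kept short because an alkoxyallene is an enol ether, and the axis is not touched.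

Step 10
Reactants: 18 4-iodophenol
Product: 19 1-iodo-4-(methoxymethoxy)benzene
Conditions: MOMCl, iPr2NEt, CH2Cl2, 0 °C to rt
Reagents that add atoms: chloromethyl methyl ether, COCCl
Why: O-Alkylation of the phenol by the α-chloro ether; the carbon–iodine bond is untouched, and the same protecting group as on 17 allows one final deprotection.

Step 11
Reactants: 17 (Sa)-2-methoxy-5-[4-(methoxymethoxy)-3-(3-methylbut-2-en-1-yl)phenyl]penta-2,3-dienoic acid; 19 1-iodo-4-(methoxymethoxy)benzene
Product: 20 (R)-3-methoxy-4-[4-(methoxymethoxy)phenyl]-5-{[4-(methoxymethoxy)-3-(3-methylbut-2-en-1-yl)phenyl]methyl}furan-2(5H)-one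
Conditions: Pd(PPh3)4 (5 mol %), iPr2NEt (2 equiv), degassed MeCN, 65 °C
Reagents that add atoms: none
Why: Oxidative addition of 19 to zerovalent palladium gives an arylpalladium iodide (divalent palladium), which binds the C4=C5 bond of the ammonium allenoate on the face that carries the methoxy group and adds syn, aryl to the central carbon C4 and palladium to C5. The allylpalladium species so formed has the carboxylate cis to C5, and the carboxylate oxygen displaces palladium from C5 from the opposite face, which forms O1–C5, closes the lactone and returns zerovalent palladium. The closest known reaction is the zerovalent-palladium-catalysed coupling–cyclisation of optically active 2,3-allenoic acids with aryl iodides to 4-aryl butenolides; the 2-methoxy group is the only new feature. The ring closes in the endo mode with respect to the C4=C5 allene bond (five-membered, both carbons of the attacked bond in the ring); seen from the σ-allyl complex it is an in-plane 5-exo-tet displacement and so carries no stereoelectronic penalty. C5 is controlled by the allene axis alone: its H and CH2-aryl groups are not touched and the tethered oxygen can only arrive from the carboxyl side, so the (Sa) axis should give (R)-C5, whether the order of events is carbopalladation–displacement or anti-oxypalladation–reductive elimination. The step needs aryl transfer to C4 only, which is inherent in allene carbopalladation because only the central carbon leads to an allyl complex, and attack at C5 only, which is secured because attack at the methoxy-bearing terminus C3 would give a three-membered lactone. It also needs ring closure to outrun η3–η1–η3 exchange, β-hydride loss toward the benzylic CH2 and proton-induced cyclisation without aryl transfer; the amine-paired carboxylate held next to C5, the absence of silver salts or strong acid and the moderate temperature serve this. The weak amine base should not remove the γ-proton at C5 of 20, which the 3-methoxy donor should make less acidic than in a plain butenolide.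

Step 12
Reactants: 20 (R)-3-methoxy-4-[4-(methoxymethoxy)phenyl]-5-{[4-(methoxymethoxy)-3-(3-methylbut-2-en-1-yl)phenyl]methyl}furan-2(5H)-one
Product: 21 (R)-4-(4-hydroxyphenyl)-5-{[4-hydroxy-3-(3-methylbut-2-en-1-yl)phenyl]methyl}-3-methoxyfuran-2(5H)-one
Conditions: HCl (1.25 M in MeOH, 3 equiv), MeOH, 0 °C to rt, monitored; NaHCO3 quench when both acetals are gone
Reagents that add atoms: none
Why: Acid-catalysed acetal exchange with methanol: protonation of an acetal oxygen and loss of the phenol are far faster than protonation of the trisubstituted prenyl alkene, so both phenols should be freed before chroman formation sets in. The lactone and the carbonyl-flanked enol ether should persist, and C5 is not enolised under these conditions.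

## Compound list

1 | methyl 3-(4-hydroxyphenyl)propanoate | COC(=O)CCc1ccc(O)cc1 | starting material
2 | methyl 3-(3-bromo-4-hydroxyphenyl)propanoate | COC(=O)CCc1ccc(O)c(Br)c1 | intermediate
3 | methyl 3-[3-bromo-4-(methoxymethoxy)phenyl]propanoate | COC(=O)CCc1ccc(OCOC)c(Br)c1 | intermediate
4 | tributyl(3-methylbut-2-en-1-yl)stannane | CCCC[Sn](CCCC)(CCCC)CC=C(C)C | starting material
5 | methyl 3-[4-(methoxymethoxy)-3-(3-methylbut-2-en-1-yl)phenyl]propanoate | COC(=O)CCc1ccc(OCOC)c(CC=C(C)C)c1 | intermediate
6 | 3-[4-(methoxymethoxy)-3-(3-methylbut-2-en-1-yl)phenyl]propanoic acid | OC(=O)CCc1ccc(OCOC)c(CC=C(C)C)c1 | intermediate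
7 | methyl 2-chloro-2-methoxyacetate | COC(Cl)C(=O)OC | starting material
8 | triphenylphosphane | c1ccc(cc1)P(c1ccccc1)c1ccccc1 | starting material
9 | (1,2-dimethoxy-2-oxoethyl)triphenylphosphonium chloride | COC(C(=O)OC)[P+](c1ccccc1)(c1ccccc1)c1ccccc1.[Cl-] | intermediate
10 | 3-[4-(methoxymethoxy)-3-(3-methylbut-2-en-1-yl)phenyl]propanoyl chloride | ClC(=O)CCc1ccc(OCOC)c(CC=C(C)C)c1 | intermediate
11 | methyl 2-methoxy-2-(triphenyl-λ5-phosphanylidene)acetate | COC(=O)C(OC)=P(c1ccccc1)(c1ccccc1)c1ccccc1 | intermediate
12 | 3-[4-(methoxymethoxy)-3-(3-methylbut-2-en-1-yl)phenyl]prop-1-en-1-one (ketene) | O=C=CCc1ccc(OCOC)c(CC=C(C)C)c1 | intermediate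
13 | methyl 2-methoxy-5-[4-(methoxymethoxy)-3-(3-methylbut-2-en-1-yl)phenyl]penta-2,3-dienoate (racemic) | COC(=O)C(OC)=C=CCc1ccc(OCOC)c(CC=C(C)C)c1 | intermediate
14 | 2-methoxy-5-[4-(methoxymethoxy)-3-(3-methylbut-2-en-1-yl)phenyl]penta-2,3-dienoic acid (racemic) | OC(=O)C(OC)=C=CCc1ccc(OCOC)c(CC=C(C)C)c1 | intermediate
15 | cinchonidine or cinchonine (alkaloid stereocentres unspecified here and in 16) | C=CC1CN2CCC1CC2C(c1ccnc2ccccc12)O | starting material
16 | cinchonidinium or cinchoninium (Sa)-2-methoxy-5-[4-(methoxymethoxy)-3-(3-methylbut-2-en-1-yl)phenyl]penta-2,3-dienoate (1:1 salt) | [O-]C(=O)C(OC)=[C@]=C([H])Cc1ccc(OCOC)c(CC=C(C)C)c1.C=CC1C[NH+]2CCC1CC2C(c1ccnc2ccccc12)O | intermediate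
17 | (Sa)-2-methoxy-5-[4-(methoxymethoxy)-3-(3-methylbut-2-en-1-yl)phenyl]penta-2,3-dienoic acid | OC(=O)C(OC)=[C@]=C([H])Cc1ccc(OCOC)c(CC=C(C)C)c1 | intermediate
18 | 4-iodophenol | Oc1ccc(I)cc1 | starting material
19 | 1-iodo-4-(methoxymethoxy)benzene | COCOc1ccc(I)cc1 | intermediate
20 | (R)-3-methoxy-4-[4-(methoxymethoxy)phenyl]-5-{[4-(methoxymethoxy)-3-(3-methylbut-2-en-1-yl)phenyl]methyl}furan-2(5H)-one | COC1=C(c2ccc(OCOC)cc2)[C@@H](Cc2ccc(OCOC)c(CC=C(C)C)c2)OC1=O | intermediate
21 | (R)-4-(4-hydroxyphenyl)-5-{[4-hydroxy-3-(3-methylbut-2-en-1-yl)phenyl]methyl}-3-methoxyfuran-2(5H)-one | COC1=C(c2ccc(O)cc2)[C@@H](Cc2ccc(O)c(CC=C(C)C)c2)OC1=O | target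

## Step count and least certain steps

Total step count: 12. Longest linear sequence: 10 steps (1, 2, 3, 4, 6, 7, 8, 9, 11, 12); steps 5 and 10 prepare the two coupling partners.

**Step 11 (key step).** The most likely failure is loss of the axial information before the ring closes. This can happen by η3–η1–η3 exchange or bimolecular palladium exchange in the allylpalladium intermediate, which the methoxy donor may make longer-lived, or by reversible addition of phosphine or iodide to the allenoate. Other exits are β-hydride loss toward the benzylic CH2 and proton-induced cyclisation without aryl transfer.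

The fallback sets out from 17 and comes back at 20, and separates ring closure from arylation. Treatment of 17 with copper dibromide CuBr2 in acetone/water at rt is a halolactonisation of a 2,3-allenoic acid. Bromine goes to the central carbon and the tethered oxygen to C5 from the carboxyl side, so the same axis-to-centre transfer should give (R)-4-bromo-3-methoxy-5-{[4-(methoxymethoxy)-3-(3-methylbut-2-en-1-yl)phenyl]methyl}furan-2(5H)-one F1. A Suzuki–Miyaura coupling of F1 with [4-(methoxymethoxy)phenyl]boronic acid F2 (Pd(PPh3)4, KF, toluene/water, 60 °C; the weak fluoride base spares the C5 proton) should then give 20.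

**Step 6.** The likely failures are dimerisation of the aldoketene faster than olefination, incomplete formation of the ylide by the amine, and base-induced migration of the cumulated bonds into a conjugated dienoate.

The fallback sets out from 6 and comes back at 13, building the allene by elimination instead of olefination. Acid chloride 10, made as in step 6, acylates the lithium enolate of methyl 2-methoxyacetate F3 (2 equiv, LiN(SiMe3)2, THF, −78 °C; crossed Claisen condensation) to give methyl 2-methoxy-5-[4-(methoxymethoxy)-3-(3-methylbut-2-en-1-yl)phenyl]-3-oxopentanoate F4. Its enolate (LiN(SiMe3)2, 1 equiv) is O-sulfonylated with Tf2O at −78 °C to give methyl 2-methoxy-5-[4-(methoxymethoxy)-3-(3-methylbut-2-en-1-yl)phenyl]-3-{[(trifluoromethyl)sulfonyl]oxy}pent-2-enoate F5. A further equivalent of LiN(SiMe3)2 removes the γ-proton, and loss of triflate from the dienolate (vinylogous E1cB elimination, the known one-pot passage from β-keto esters to allenyl esters) should give 13.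

**Step 8.** The salt pair may not discriminate: the salts may fail to crystallise or may co-crystallise, so the enantiopurity stalls.

The fallback sets out from 13 and comes back at 17, moving the separation to the ester stage and changing its principle. Racemic 13 is separated by preparative chromatography on a chiral stationary phase to give methyl (Sa)-2-methoxy-5-[4-(methoxymethoxy)-3-(3-methylbut-2-en-1-yl)phenyl]penta-2,3-dienoate F6. Saponification as in step 7 (LiOH·H2O, THF/H2O, 0 °C; cold acidification to pH 4) gives 17 directly, and steps 8 and 9 are not needed.

**Step 12.** The likely failure is acid-catalysed cyclisation of the liberated ortho-prenylphenol to the chroman, or addition of HCl or methanol across the prenyl alkene, before the second acetal has gone.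

The fallback sets out from 20 and comes back at 21, and replaces Brønsted-acid solvolysis by silyl transfer in a buffered medium. TMSOTf with 2,2'-bipyridyl in MeCN at 0 °C converts aryl methoxymethyl ethers into aryl silyl ethers without free acid. This gives (R)-3-methoxy-4-[4-(trimethylsilyloxy)phenyl]-5-{[3-(3-methylbut-2-en-1-yl)-4-(trimethylsilyloxy)phenyl]methyl}furan-2(5H)-one F7, which is hydrolysed to 21 on addition of water.

**Step 3.** The likely failures are sluggish oxidative addition to the electron-rich, ortho-alkoxy aryl bromide, and transfer of the allyl group with transposition (1,1-dimethylallyl isomer) or alkene migration at the temperature needed.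

The fallback sets out from 1 and comes back at 5, and does without the halide and the metal-catalysed coupling. The sodium phenoxide of 1 (NaH, toluene, rt) is C-alkylated at the ortho position by 1-bromo-3-methylbut-2-ene F8; phenoxide ortho-alkylation is favoured in a non-polar solvent, and the para position is blocked. This gives methyl 3-[4-hydroxy-3-(3-methylbut-2-en-1-yl)phenyl]propanoate F9, which is separated from O-alkylated material and protected (MOMCl, iPr2NEt, CH2Cl2) to give 5. Steps 1 and 2 are then not needed.

## Further compounds

F1 | step 11 | (R)-4-bromo-3-methoxy-5-{[4-(methoxymethoxy)-3-(3-methylbut-2-en-1-yl)phenyl]methyl}furan-2(5H)-one | COC1=C(Br)[C@@H](Cc2ccc(OCOC)c(CC=C(C)C)c2)OC1=O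
F2 | step 11 | [4-(methoxymethoxy)phenyl]boronic acid | COCOc1ccc(B(O)O)cc1
F3 | step 6 | methyl 2-methoxyacetate | COCC(=O)OC
F4 | step 6 | methyl 2-methoxy-5-[4-(methoxymethoxy)-3-(3-methylbut-2-en-1-yl)phenyl]-3-oxopentanoate | COC(=O)C(OC)C(=O)CCc1ccc(OCOC)c(CC=C(C)C)c1
F5 | step 6 | methyl 2-methoxy-5-[4-(methoxymethoxy)-3-(3-methylbut-2-en-1-yl)phenyl]-3-{[(trifluoromethyl)sulfonyl]oxy}pent-2-enoate | COC(=O)C(OC)=C(OS(=O)(=O)C(F)(F)F)CCc1ccc(OCOC)c(CC=C(C)C)c1
F6 | step 8 | methyl (Sa)-2-methoxy-5-[4-(methoxymethoxy)-3-(3-methylbut-2-en-1-yl)phenyl]penta-2,3-dienoate | COC(=O)C(OC)=[C@]=C([H])Cc1ccc(OCOC)c(CC=C(C)C)c1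
F7 | step 12 | (R)-3-methoxy-4-[4-(trimethylsilyloxy)phenyl]-5-{[3-(3-methylbut-2-en-1-yl)-4-(trimethylsilyloxy)phenyl]methyl}furan-2(5H)-one | COC1=C(c2ccc(O[Si](C)(C)C)cc2)[C@@H](Cc2ccc(O[Si](C)(C)C)c(CC=C(C)C)c2)OC1=O
F8 | step 3 | 1-bromo-3-methylbut-2-ene | CC(C)=CCBr
F9 | step 3 | methyl 3-[4-hydroxy-3-(3-methylbut-2-en-1-yl)phenyl]propanoate | COC(=O)CCc1ccc(O)c(CC=C(C)C)c1
A1 | alternative 1 | (4S,5R)-cis-4-[4-(tert-butyldimethylsilyloxy)phenyl]-5-{[4-(tert-butyldimethylsilyloxy)phenyl]methyl}dihydrofuran-2(3H)-one | O=C1C[C@@H](c2ccc(O[Si](C)(C)C(C)(C)C)cc2)[C@@H](Cc2ccc(O[Si](C)(C)C(C)(C)C)cc2)O1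
A2 | alternative 1 | 1,3-bis[4-(tert-butyldimethylsilyloxy)phenyl]propan-2-yl 2-diazoacetate | [N-]=[N+]=CC(=O)OC(Cc1ccc(O[Si](C)(C)C(C)(C)C)cc1)Cc1ccc(O[Si](C)(C)C(C)(C)C)cc1
A3 | alternative 2 | (R)-4-[4-(tert-butyldimethylsilyloxy)phenyl]-5-{[4-(tert-butyldimethylsilyloxy)-3-(3-methylbut-2-en-1-yl)phenyl]methyl}-3-methoxyfuran-2(5H)-one | COC1=C(c2ccc(O[Si](C)(C)C(C)(C)C)cc2)[C@@H](Cc2ccc(O[Si](C)(C)C(C)(C)C)c(CC=C(C)C)c2)OC1=O
A4 | alternative 2 | 4-hydroxy-2-methoxy-3-[4-(tert-butyldimethylsilyloxy)phenyl]-4-{[4-(tert-butyldimethylsilyloxy)-3-(3-methylbut-2-en-1-yl)phenyl]methyl}cyclobut-2-en-1-one (racemic) | O=C1C(OC)=C(c2ccc(O[Si](C)(C)C(C)(C)C)cc2)C1(O)Cc1ccc(O[Si](C)(C)C(C)(C)C)c(CC=C(C)C)c1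
A5 | alternative 2 | 3,4-dimethoxycyclobut-3-ene-1,2-dione (dimethyl squarate) | COC1=C(OC)C(=O)C1=O
A6 | alternative 3 | (R)-3-hydroxy-4-[4-(methoxymethoxy)phenyl]-5-{[4-(methoxymethoxy)-3-(3-methylbut-2-en-1-yl)phenyl]methyl}furan-2(5H)-one | OC1=C(c2ccc(OCOC)cc2)[C@@H](Cc2ccc(OCOC)c(CC=C(C)C)c2)OC1=O
A7 | alternative 3 | (2R,3R)-2-[4-(methoxymethoxy)phenyl]-3-{[4-(methoxymethoxy)-3-(3-methylbut-2-en-1-yl)phenyl]methyl}oxirane (trans) | COCOc1ccc([C@H]2O[C@@H]2Cc2ccc(OCOC)c(CC=C(C)C)c2)cc1
A8 | alternative 3 | carbon monoxide | [C-]#[O+]
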